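A stalling flask can pass for an equilibrium. I started from the charges, the readings and the questions.

| flask | substrate | salt in the second phase | spent carrier | added ligand | remark | volume of the second phase over the first |
|---|---|---|---|---|---|---|
| Tuesday's | 0.20 mM | 0.30 mM | 10 µM | 26 µM | the very flask that is asked about, followed so far |  |
| Wednesday's | 0.30 mM | 0.30 mM | 10 µM | 26 µM | run made earlier |  |
| flask | 0.20 mM | 0.300 mM | 10 µM | 26 µM |  | 1.0 |

- Tuesday's (time / s: target / %, substrate / %): 15.0: 7.8, 88.6; 25.0: 11.9, 86.3; 40.0: 14.5, 83.2; 50.0: 16.4, 82.7
- Wednesday's (time / s: target / %, substrate / %): 15.0: 6.8, 91.5; 40.0: 10.6, 86.9; 80.0: 15.1, 83.3; 120: 16.8, 82.4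

(scatter of a reading: 1 percentage point)

- charges count per volume of the first phase; a concentration in a rate is the amount of a species over the volume of its own phase; every rate counts per litre of the first phase
- the earlier runs hold the two phases in the same ratio of volumes as the flask asked about
- no earlier run changes the charge of spent carrier; that part of a forecast is a guess
- no earlier run changes the charge of salt in the second phase; that part of a forecast is a guess

- factor on the rate of making target when 30% of the substrate are converted if salt in the second phase is charged twice over
- factor on the rate when 30% of the substrate are converted if spent carrier is charged at 100 µM instead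

Wednesday's run slowed to a crawl at 50.4 µM of target, with 82.4% of its substrate still present, so I suspected the carrier. I supposed that each target costs a fixed share of it, which, with the substrate taken as constant, makes the rate fall on a straight line against target made. Wednesday's rate was 0.337 µM s⁻¹ around 38.5 µM of target and 0.128 µM s⁻¹ around 47.9 µM. That line reaches zero at 53.5 µM, which I called the target budget: the target one charge of carrier makes before it is lost. But one point more on the last reading moves it to 65.6 µM.

Per carrier charged, the budget reads 5.35, a selectivity factor of target made against carrier lost. Each carrier lost then takes 6.35 substrate, so the flask's conversion should stop near 31.7%, and the 30% asked about lies just short of that crossing. There I reckoned 9.45 µM of carrier lost, nearly all of the charge. With the budget taken as independent of salt, that reckoned loss has no salt term, and I expected a factor near 1 for doubled salt. Taking the rate as proportional to the surviving carrier and leaving the added ligand out, for 100 µM of carrier I reckoned the surviving amounts' ratio, 164, or 44.7 with the shifted reading.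

The forecast, which differs from mine, gave 3 for doubled salt and 2.7 for the larger carrier charge: “Both forecasts are guesses.”

The flask gave 1.03 for doubled salt and 163 for the larger carrier charge, under this scheme:

    substrate + fresh carrier → target + spent carrier (k = 1040 L mol⁻¹ s⁻¹)
    substrate + fresh carrier → spent catalyst (k = 167 L mol⁻¹ s⁻¹)
    added ligand + fresh carrier ⇌ idle complex (K = 99000 L mol⁻¹, k = 1210 L mol⁻¹ s⁻¹)
    spent carrier + salt in the second phase ⇌ fresh carrier + spent salt in the second phase (K = 1.83, k = 3820 L mol⁻¹ s⁻¹)

When 30% of the substrate was converted in the flask, at 4.41 min, spent catalyst made up 83.0% of the catalyst charged, less than the 94.5% I had reckoned. By 30.0 min the flask had made 62.3 µM of target, between my budget of 53.5 µM and its shifted value of 65.6 µM, and spent catalyst stood at >99.9% of the catalyst charged.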